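**Plan**
- Cuts (chromanone numbering O1, C2, C3, C4, C4a, C5–C8, C8a): first the C6–prenyl bond and the ester C–O bond of the side chain (re-closed as a δ-lactone onto O7), then C4–C4a of pyranone ring B, then the O1–C2 ether bond, then the C–H bond at the side-chain stereocentre (back to a coumarin), last the Pechmann bonds.
- Forward: the coumarin ring is made first and later, as a dihydrocoumarin lactone, masks O7 and the hexanoate. O5 is benzylated, the C2–C3 unit is attached to O1, the lactone ring is reduced, ring B is closed by arene acylation, and the end game exchanges benzyl, lactone and C6–H for OH, methyl ester and prenyl.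
- Stereochemistry: C3 comes from (S)-3-hydroxybutanoate by anti-selective Fráter–Seebach methylation. C2 is set by Mitsunobu inversion (anti alcohol to syn ether, which maps onto cis-2R,3S). The side-chain centre (R) is set by ligand-controlled copper hydride conjugate reduction.
- Enabling feature: ring A is a phloroglucinol ring whose C8, ortho to O1, already carries the side chain tied back to O7. The acyl tether on O1 can therefore reach only C4a, which is activated by O1 and O5 (ortho) and O7 (para), and the base-labile cis C2/C3 pair is complete before the C4 ketone exists.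

Key step: step 7

Assumption: (S)-DTBM-SEGPHOS is taken as the ligand antipode that delivers hydride to the C4 face giving 4R; if the sense of induction is the opposite, the (R)-ligand is used.
Numbering: compounds 3–12 use coumarin numbering; ring positions of 13–17 are quoted in chromanone (target) numbering.

**Step 1**
Reactants: 1 phloroglucinol; 2 ethyl 3-oxohexanoate
Product: 3 5,7-dihydroxy-4-propyl-2H-chromen-2-one
Conditions: conc. H2SO4, 90 °C
Reagents that add atoms: none
Why: Pechmann condensation, in which acid-catalysed transesterification, ring hydroxyalkylation and dehydration join the β-keto ester to the threefold-symmetric triphenol, so only one coumarin regioisomer can form.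

**Step 2**
Reactants: 3 5,7-dihydroxy-4-propyl-2H-chromen-2-one; 4 benzyl bromide
Product: 5 7-(benzyloxy)-5-hydroxy-4-propyl-2H-chromen-2-one
Conditions: BnBr (1.0 equiv), K2CO3 (1.05 equiv), acetone, 25 °C
Reagents that add atoms: none
Why: Williamson ether synthesis in which the accessible 7-OH should react before the 5-OH, which is screened by the peri 4-propyl group, and limiting benzyl bromide keeps bis-alkylation low.

**Step 3**
Reactants: 6 tert-butyl (S)-3-hydroxybutanoate
Product: 8 tert-butyl (2S,3S)-3-hydroxy-2-methylbutanoate, via dilithium alkoxide enolate 7 (not isolated)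
Conditions: LiN(i-Pr)2 (2.2 equiv), THF, −78 to −20 °C; MeI, DMPU, −78 to 0 °C; H2O
Reagents that add atoms: methyl iodide, CI; lithium diisopropylamide, [Li+].CC(C)[N-]C(C)C (its lithium stays only in intermediate 7)
Why: Fráter–Seebach alkylation, in which the lithium-chelated alkoxide enolate 7 is methylated on the face away from the methyl group on the carbinol carbon, which should set C2 as S, anti to the C3 hydroxyl.

**Step 4**
Reactants: 5 7-(benzyloxy)-5-hydroxy-4-propyl-2H-chromen-2-one; 8 tert-butyl (2S,3S)-3-hydroxy-2-methylbutanoate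
Product: 9 tert-butyl (2S,3R)-3-{[7-(benzyloxy)-2-oxo-4-propyl-2H-chromen-5-yl]oxy}-2-methylbutanoate
Conditions: PPh3, DIAD, THF, 0 to 25 °C
Reagents that add atoms: none
Why: Mitsunobu etherification, in which the acidic coumarin 5-OH displaces the oxyphosphonium of 8 by SN2 with inversion at the carbinol carbon, turning the anti (3S) alcohol into the syn (2S,3R) aryl ether.

**Step 5**
Reactants: 9 tert-butyl (2S,3R)-3-{[7-(benzyloxy)-2-oxo-4-propyl-2H-chromen-5-yl]oxy}-2-methylbutanoate
Product: 10 tert-butyl (2S,3R)-3-{[(4R)-7-(benzyloxy)-2-oxo-4-propylchroman-5-yl]oxy}-2-methylbutanoate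
Conditions: Cu(OAc)2·H2O (5 mol %), (S)-DTBM-SEGPHOS (5 mol %), (EtO)2MeSiH (2 equiv), t-BuOH (1.2 equiv), toluene, 0 to 25 °C; aq. NH4F
Reagents that add atoms: none
Why: Copper hydride-catalysed asymmetric conjugate reduction of a 4-substituted coumarin, in which the bisphosphine-ligated hydride adds to C4 on the face chosen by the ligand and the copper enolate is protonated by t-BuOH, which should set C4 as R while the tert-butyl ester and benzyl ether stay inert and any 4S epimer is a separable diastereomer.

**Step 6**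
Reactants: 10 tert-butyl (2S,3R)-3-{[(4R)-7-(benzyloxy)-2-oxo-4-propylchroman-5-yl]oxy}-2-methylbutanoate
Product: 11 (2S,3R)-3-{[(4R)-7-(benzyloxy)-2-oxo-4-propylchroman-5-yl]oxy}-2-methylbutanoic acid
Conditions: CF3CO2H/CH2Cl2 (1:4), 0 to 25 °C
Reagents that add atoms: none
Why: Acidolysis of the tert-butyl ester through the tert-butyl cation frees the acid without base, so neither E1cB loss of the aryloxide nor epimerisation next to the carboxyl is expected, and the lactone and benzyl ether should survive the brief exposure.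

**Step 7**
Reactants: 11 (2S,3R)-3-{[(4R)-7-(benzyloxy)-2-oxo-4-propylchroman-5-yl]oxy}-2-methylbutanoic acid
Product: 13 (2R,3S,10R)-5-(benzyloxy)-2,3-dimethyl-10-propyl-2,3,9,10-tetrahydro-4H,8H-pyrano[2,3-f]chromene-4,8-dione, via mixed trifluoroacetic anhydride 12 (not isolated)
Conditions: (CF3CO)2O (2.5 equiv), CH2Cl2, 0 °C; pH 7 phosphate buffer
Reagents that add atoms: trifluoroacetic anhydride, O=C(OC(=O)C(F)(F)F)C(F)(F)F (its trifluoroacetyl group is held only by intermediate 12; none of its atoms remain in 13)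
Why: Trifluoroacetic anhydride turns acid 11 into mixed anhydride 12, which, helped by the trifluoroacetic acid released, acts as an acylium equivalent that attacks C4a to give an arenium ion, and loss of a proton gives the ketone. This is an intramolecular Friedel–Crafts acylation, the standard closure of 3-aryloxypropanoic acids to chroman-4-ones. Pyranone ring B closes in a six-membered mode, exo at the acyl carbon (the C=O stays outside the ring) and onto the arene π-bond, forming C4–C4a. No stereocentre is created: C2 and C3 arrive intact from 11 and the lactone centre is untouched, and the base-free medium at 0 °C should avoid enolisation at C3 and loss of the aryloxide. The step needs regio- and chemoselectivity: the tether on O1 reaches only its two ortho carbons, of which C8 is fully substituted by the lactone-bound side chain, while C4a is activated by O1 and O5 (ortho) and O7 (para). The one remaining ring CH (C6) can only be acylated intermolecularly, which the fast six-ring closure should outrun.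

**Step 8**
Reactants: 13 (2R,3S,10R)-5-(benzyloxy)-2,3-dimethyl-10-propyl-2,3,9,10-tetrahydro-4H,8H-pyrano[2,3-f]chromene-4,8-dione
Product: 14 (2R,3S,10R)-5-hydroxy-2,3-dimethyl-10-propyl-2,3,9,10-tetrahydro-4H,8H-pyrano[2,3-f]chromene-4,8-dione
Conditions: H2 (1 atm), Pd/C (10 wt %), EtOAc, 25 °C
Reagents that add atoms: none
Why: Hydrogenolysis of the benzyl aryl ether under neutral conditions should leave the oxygen-conjugated ketone, the lactone (no alcohol solvent) and the cis methyl pair untouched, and the freed 5-OH is held by a hydrogen bond to the C4 carbonyl.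

**Step 9**
Reactants: 14 (2R,3S,10R)-5-hydroxy-2,3-dimethyl-10-propyl-2,3,9,10-tetrahydro-4H,8H-pyrano[2,3-f]chromene-4,8-dione; 15 prenyl bromide (1-bromo-3-methylbut-2-ene)
Product: 17 methyl (3R)-3-[(2R,3S)-5,7-dihydroxy-2,3-dimethyl-6-(3-methylbut-2-en-1-yl)-4-oxo-3,4-dihydro-2H-chromen-8-yl]hexanoate, via sodium 7-phenoxide methyl ester 16 (not isolated)
Conditions: NaOMe (1.0 equiv), MeOH, 0 °C; then prenyl bromide (1.2 equiv), 0 to 25 °C
Reagents that add atoms: sodium methoxide, [Na+].[O-]C (its methoxy group becomes the ester OCH3; sodium stays only in 16)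
Why: Methanolysis of the activated aryl ester (O7 is para to the ketone, so its phenoxide is a good leaving group) gives phenoxide 16, which undergoes phenoxide C-alkylation by prenyl bromide at C6, the only unsubstituted ring carbon, in hydrogen-bonding methanol and then tautomerises, while the single equivalent of base leaves no free methoxide to enolise C3.

**Compound list**
1 | phloroglucinol | Oc1cc(O)cc(O)c1 | starting material
2 | ethyl 3-oxohexanoate | CCCC(=O)CC(=O)OCC | starting material
3 | 5,7-dihydroxy-4-propyl-2H-chromen-2-one | CCCC1=CC(=O)Oc2cc(O)cc(O)c12 | intermediate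
4 | benzyl bromide | BrCc1ccccc1 | starting material
5 | 7-(benzyloxy)-5-hydroxy-4-propyl-2H-chromen-2-one | CCCC1=CC(=O)Oc2cc(OCc3ccccc3)cc(O)c12 | intermediate
6 | tert-butyl (S)-3-hydroxybutanoate | C[C@H](O)CC(=O)OC(C)(C)C | starting material
7 | dilithium alkoxide enolate of 6 (formed in the flask) | [Li+].[Li+].C[C@H]([O-])/C=C(\[O-])OC(C)(C)C | intermediate
8 | tert-butyl (2S,3S)-3-hydroxy-2-methylbutanoate | C[C@H](O)[C@H](C)C(=O)OC(C)(C)C | intermediate
9 | tert-butyl (2S,3R)-3-{[7-(benzyloxy)-2-oxo-4-propyl-2H-chromen-5-yl]oxy}-2-methylbutanoate | CCCC1=CC(=O)Oc2cc(OCc3ccccc3)cc(O[C@H](C)[C@H](C)C(=O)OC(C)(C)C)c12 | intermediate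
10 | tert-butyl (2S,3R)-3-{[(4R)-7-(benzyloxy)-2-oxo-4-propylchroman-5-yl]oxy}-2-methylbutanoate | CCC[C@H](CC(=O)O1)c2c(O[C@H](C)[C@H](C)C(=O)OC(C)(C)C)cc(OCc3ccccc3)cc21 | intermediate
11 | (2S,3R)-3-{[(4R)-7-(benzyloxy)-2-oxo-4-propylchroman-5-yl]oxy}-2-methylbutanoic acid | CCC[C@H](CC(=O)O1)c2c(O[C@H](C)[C@H](C)C(=O)O)cc(OCc3ccccc3)cc21 | intermediate
12 | mixed anhydride of 11 with trifluoroacetic acid (formed in the flask) | CCC[C@H](CC(=O)O1)c2c(O[C@H](C)[C@H](C)C(=O)OC(=O)C(F)(F)F)cc(OCc3ccccc3)cc21 | intermediate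
13 | (2R,3S,10R)-5-(benzyloxy)-2,3-dimethyl-10-propyl-2,3,9,10-tetrahydro-4H,8H-pyrano[2,3-f]chromene-4,8-dione | CCC[C@H](CC(=O)O1)c2c3O[C@H](C)[C@H](C)C(=O)c3c(OCc4ccccc4)cc21 | intermediate
14 | (2R,3S,10R)-5-hydroxy-2,3-dimethyl-10-propyl-2,3,9,10-tetrahydro-4H,8H-pyrano[2,3-f]chromene-4,8-dione | CCC[C@H](CC(=O)O1)c2c3O[C@H](C)[C@H](C)C(=O)c3c(O)cc21 | intermediate
15 | prenyl bromide (1-bromo-3-methylbut-2-ene) | CC(C)=CCBr | starting material
16 | sodium 7-phenoxide of methyl (3R)-3-[(2R,3S)-5,7-dihydroxy-2,3-dimethyl-4-oxochroman-8-yl]hexanoate (formed in the flask) | CCC[C@H](CC(=O)OC)c1c([O-])cc(O)c2c1O[C@H](C)[C@H](C)C2=O.[Na+] | intermediate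
17 | methyl (3R)-3-[(2R,3S)-5,7-dihydroxy-2,3-dimethyl-6-(3-methylbut-2-en-1-yl)-4-oxo-3,4-dihydro-2H-chromen-8-yl]hexanoate | CCC[C@H](CC(=O)OC)c1c(O)c(CC=C(C)C)c(O)c2c1O[C@H](C)[C@H](C)C2=O | target

**Count**
Total steps: 9. Longest linear sequence: 8 steps (1, 2, 4, 5, 6, 7, 8, 9 from phloroglucinol); step 3 is a one-step side branch.

**Steps most likely to fail**

Step 5. Hydride transfer to the fully substituted, electron-rich C3=C4 bond next to the bulky 5-alkoxy group may be slow. Face selectivity may be eroded by the resident side-chain centres, and the lactone carbonyl may be reduced on to the lactol. The fallback sets the same centre by delivering carbon instead of hydrogen to C4.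
- It sets out from 1: condensation with ethyl propiolate (ZnCl2, dioxane, 90 °C) should give 5,7-dihydroxy-2H-chromen-2-one F1.
- Monobenzylation with 4 (K2CO3, acetone) should give 7-(benzyloxy)-5-hydroxy-2H-chromen-2-one F2.
- Mitsunobu coupling with 8 (PPh3, DIAD, THF) should give tert-butyl (2S,3R)-3-{[7-(benzyloxy)-2-oxo-2H-chromen-5-yl]oxy}-2-methylbutanoate F3.
- Copper-catalysed asymmetric conjugate addition of n-PrMgBr then comes back to the route at 10. Conditions: CuBr·SMe2 (5 mol %), 1-[2-(diphenylphosphino)ferrocenyl]ethyldicyclohexylphosphine in the antipode that gives 4R, t-BuOMe, −78 °C, where the tert-butyl ester should tolerate the Grignard reagent.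

Step 4. Dehydration of the activated β-hydroxy ester (loss of the oxyphosphonium together with the acidic α-hydrogen, giving the tiglate) may outrun SN2 attack by the sterically screened phenol. The fallback removes the acidic α-hydrogen by working at the alcohol oxidation level.
- It sets out from 8: LiAlH4 (THF, 0 °C) should give (2R,3S)-2-methylbutane-1,3-diol F4.
- TBSCl and imidazole (CH2Cl2, 0 °C) should silylate the primary hydroxyl to give (2S,3R)-4-[(tert-butyldimethylsilyl)oxy]-3-methylbutan-2-ol F5.
- Mitsunobu coupling of F5 with 5 should give 7-(benzyloxy)-5-{[(2R,3R)-4-[(tert-butyldimethylsilyl)oxy]-3-methylbutan-2-yl]oxy}-4-propyl-2H-chromen-2-one F6.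
- Copper hydride reduction under the conditions of step 5 should give (4R)-7-(benzyloxy)-5-{[(2R,3R)-4-[(tert-butyldimethylsilyl)oxy]-3-methylbutan-2-yl]oxy}-4-propylchroman-2-one F7.
- HF·pyridine (THF) should free (4R)-7-(benzyloxy)-5-{[(2R,3R)-4-hydroxy-3-methylbutan-2-yl]oxy}-4-propylchroman-2-one F8.
- Oxidation of the primary alcohol with TEMPO (cat.) and PhI(OAc)2 in MeCN/H2O comes back to the route at 11.

Step 9. O-alkylation at O7 and a second alkylation at C6 may compete with the single C-alkylation, and C3 may epimerise if free methoxide persists. The fallback reaches the C6–C bond by a sigmatropic shift from O7.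
- It sets out from 14: NaOMe (0.1 equiv) in MeOH at 0 °C, then AcOH, should give methyl (3R)-3-[(2R,3S)-5,7-dihydroxy-2,3-dimethyl-4-oxochroman-8-yl]hexanoate F9.
- 3-Chloro-3-methylbut-1-yne with CuCl2·2H2O (cat.) and DBU in MeCN at 0 °C should etherify the free 7-OH (the 5-OH is held by the carbonyl) to give methyl (3R)-3-[(2R,3S)-5-hydroxy-2,3-dimethyl-7-[(2-methylbut-3-yn-2-yl)oxy]-4-oxochroman-8-yl]hexanoate F10.
- Semihydrogenation (H2, Pd/CaCO3 poisoned with Pb(OAc)2, quinoline, EtOAc) should give methyl (3R)-3-[(2R,3S)-5-hydroxy-2,3-dimethyl-7-[(2-methylbut-3-en-2-yl)oxy]-4-oxochroman-8-yl]hexanoate F11.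
- Heating in toluene at about 110 °C should bring about an aromatic Claisen rearrangement to C6 (C8 is blocked) with allylic transposition, which comes back to the route at 17.

**Further compounds**
F1 | step 5 | 5,7-dihydroxy-2H-chromen-2-one | O=C1C=Cc2c(O)cc(O)cc2O1
F2 | step 5 | 7-(benzyloxy)-5-hydroxy-2H-chromen-2-one | O=C1C=Cc2c(O)cc(OCc3ccccc3)cc2O1
F3 | step 5 | tert-butyl (2S,3R)-3-{[7-(benzyloxy)-2-oxo-2H-chromen-5-yl]oxy}-2-methylbutanoate | O=C1C=Cc2c(O[C@H](C)[C@H](C)C(=O)OC(C)(C)C)cc(OCc3ccccc3)cc2O1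
F4 | step 4 | (2R,3S)-2-methylbutane-1,3-diol | C[C@H](O)[C@H](C)CO
F5 | step 4 | (2S,3R)-4-[(tert-butyldimethylsilyl)oxy]-3-methylbutan-2-ol | C[C@H](O)[C@H](C)CO[Si](C)(C)C(C)(C)C
F6 | step 4 | 7-(benzyloxy)-5-{[(2R,3R)-4-[(tert-butyldimethylsilyl)oxy]-3-methylbutan-2-yl]oxy}-4-propyl-2H-chromen-2-one | CCCC1=CC(=O)Oc2cc(OCc3ccccc3)cc(O[C@H](C)[C@H](C)CO[Si](C)(C)C(C)(C)C)c12
F7 | step 4 | (4R)-7-(benzyloxy)-5-{[(2R,3R)-4-[(tert-butyldimethylsilyl)oxy]-3-methylbutan-2-yl]oxy}-4-propylchroman-2-one | CCC[C@H](CC(=O)O1)c2c(O[C@H](C)[C@H](C)CO[Si](C)(C)C(C)(C)C)cc(OCc3ccccc3)cc21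
F8 | step 4 | (4R)-7-(benzyloxy)-5-{[(2R,3R)-4-hydroxy-3-methylbutan-2-yl]oxy}-4-propylchroman-2-one | CCC[C@H](CC(=O)O1)c2c(O[C@H](C)[C@H](C)CO)cc(OCc3ccccc3)cc21
F9 | step 9 | methyl (3R)-3-[(2R,3S)-5,7-dihydroxy-2,3-dimethyl-4-oxochroman-8-yl]hexanoate | CCC[C@H](CC(=O)OC)c1c(O)cc(O)c2c1O[C@H](C)[C@H](C)C2=O
F10 | step 9 | methyl (3R)-3-[(2R,3S)-5-hydroxy-2,3-dimethyl-7-[(2-methylbut-3-yn-2-yl)oxy]-4-oxochroman-8-yl]hexanoate | CCC[C@H](CC(=O)OC)c1c(OC(C)(C)C#C)cc(O)c2c1O[C@H](C)[C@H](C)C2=O
F11 | step 9 | methyl (3R)-3-[(2R,3S)-5-hydroxy-2,3-dimethyl-7-[(2-methylbut-3-en-2-yl)oxy]-4-oxochroman-8-yl]hexanoate | CCC[C@H](CC(=O)OC)c1c(OC(C)(C)C=C)cc(O)c2c1O[C@H](C)[C@H](C)C2=O
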